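**The half-life.** The constants are hidden, so the readings have to supply one. G (substrate) reacts with Z, which is dissolved D and starts at nothing; J (a further species) is charged at different levels in the runs.

| flask | G | D | J | remark | time |
|---|---|---|---|---|---|
| Monday's | 18 mM | 8 mM (held) | 4.5 mM | run made earlier |  |
| Tuesday's | 18 mM | 8 mM (held) | 18 mM | run made earlier |  |
| flask | 18 mM | 8.0 mM (held) | 9.00 mM |  | 12 h |

| run | time / h | X / % | G / % |
|---|---|---|---|
| Monday's | 1.33 | 17 | 82 |
| Monday's | 4.00 | 49 | 51 |
| Monday's | 6.00 | 62 | 33 |
| Monday's | 10.0 | 80 | 17 |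
| Monday's | 15.0 | 85 | 4 |
| Tuesday's | 1.00 | 12 | 86 |
| Tuesday's | 2.00 | 26 | 76 |
| Tuesday's | 4.00 | 50 | 49 |
| Tuesday's | 8.00 | 78 | 20 |
| Tuesday's | 15.0 | 91 | 2 |

(each reading ± 2 percentage points)

- the earlier runs were read with a standard deviation of 2 percentage points
- at the start none of D is in solution
- Z is what D becomes in solution

* how much X there is at 12 h, in percent of the G charged
* concentration of Z in solution at 12 h, in percent of saturation

G at 4.00 h reads 51% on Monday and 49% on Tuesday, so J shows no effect on G within the scatter. The count therefore rests on Tuesday's readings. Its first stretch gives 3.89 h: Ts, the half-life of G, the time in which G halves. From 4.00 h to 8.00 h the reading shortens to Tf = 3.09 h, as expected if Z is climbing.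

**Two extremes.** With Ts throughout, 12 h is 3.08 half-lives and leaves G 11.8%. With Tf throughout, G falls to 6.80%. Both half-lives are read from scattered readings, so these two are estimates; my reckoning puts G in the flask between them, since the later reading Tf is shorter than the earlier Ts. X + G falls short of the charge by 3 percentage points on Monday at 10.0 h and by 7 points on Tuesday at 15.0 h, two readings from different runs on either side of 12 h. Taking the higher G with the larger gap and the lower G with the smaller gap, my reckoning puts X between 81.2% and 90.2%, with Z close to saturation.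

**The forecast.** It gives X 86% and Z 90%, holding that “the rate follows dissolved Z”. Its X lies in my range.

**The flask.** It gives X 86.1% and Z 98.7% of saturation, 8.7 points above the forecast.

    D ⇌ Z, rate k1*(csat - [Z]) (kL = 0.00386 s⁻¹)
    G + Z → X (k = 0.00727 M⁻¹ s⁻¹)
    Z + X → E (k = 1.91 × 10⁻⁴ M⁻¹ s⁻¹)
    Z ⇌ L (K = 13.0, k = 0.00169 s⁻¹)
    Z + J → Q (k = 0.0161 M⁻¹ s⁻¹)

G stands at 10.4% after 12.0 h, down from 35.3% at 6.00 h, a half-life of 3.40 h between Tf and Ts. The neighbour flask read at 5.0 h, with the same charges, holds G 42.9%, against 41.0% counted with Ts.

The data were computed from invented constants; noise was put on by code.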